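**Plan**

- Retrosynthesis: the C7 carbinol is taken back to its ketone, and the 14-membered carbocycle is then cut at C9–C10, the allyl–allyl σ-bond in the middle of the C19=C8–C9–C10–C11=C12 1,5-diene.
- Enabling feature: C8 carries two equivalent methylene arms (C9 and C19) next to the C7 oxygen. With C7 as a ketone, a C10 allyl radical can add to one arm of a 2-(sulfonylmethyl)allyl unit while the other arm loses the sulfonyl group and becomes the exocyclic alkene.
- Further cuts: oxane O–C15 (C4–OH onto the isopropenyl group), C7–C8 (lactone plus 2-lithioallyl alkoxide), the C3–C4 epoxide, C5–C6 with the 3E alkene (Johnson–Claisen), C3–C4 (Grignard), C10–C11 and C12–CH3 (carboalumination), and the ring alkene of (R)-limonene.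
- Forward order: limonene is opened to a chain centred on C1; the west arm becomes the 11E allyl silyl ether; the east arm becomes 3E ester, epoxide, γ-lactone and enone; the oxane closes, then the 14-membered ring, then C7 is reduced.
- Stereochemistry: C1 from (R)-limonene; C3 and C4 from Shi epoxidation followed by invertive lactonisation at C4; 11E from syn-carboalumination; C7 from CBS reduction.

Key step: step 14

Remark: cembrane numbering is used throughout: C1 = ring CH bonded to C15 (the CMe2 carbon on the ether oxygen), C3 = CH–OAc, C4 = C(CH3)–O, C7 = CH–OH, C8 = C(=C19H2), C11=C12(CH3). Commercial (R)-(+)-limonene of high enantiomeric purity is assumed.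

**Route**

Step 1
Reactants: 1 (R)-(+)-limonene
Product: 3 (5R)-7,7-dimethoxy-5-(prop-1-en-2-yl)heptan-2-one, via keto aldehyde 2 (not isolated)
Conditions: O3 (1.0 equiv), CH2Cl2/MeOH, −78 °C; Me2S, −78 °C → rt; then TsOH·H2O (cat.), MeOH, rt
Reagents that add atoms: ozone, O=[O+][O-]; methanol, CO
Why: Chemoselective ozonolysis: the trisubstituted ring alkene is more electron-rich than the 1,1-disubstituted side-chain alkene and should be cleaved first by one equivalent of ozone, and acid-catalysed acetal formation in methanol then masks only the aldehyde, the limonene stereocentre (future C1) being untouched.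

Step 2
Reactants: 3 (5R)-7,7-dimethoxy-5-(prop-1-en-2-yl)heptan-2-one
Product: 5 (5R)-7,7-dimethoxy-5-(prop-1-en-2-yl)hept-1-yne, via enol phosphate 4 (not isolated)
Conditions: LiN(iPr)2 (1.1 equiv), THF, −78 °C; ClP(O)(OEt)2, −78 °C → rt; LiN(iPr)2 (2.3 equiv), −78 °C → rt; H2O
Reagents that add atoms: none
Why: Kinetic deprotonation on the methyl side, O-phosphorylation and base-induced elimination of diethyl phosphate from the terminal enol phosphate should give the terminal alkyne (ketone-to-alkyne conversion through an enol phosphate), which the acetal and the isopropenyl group tolerate.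

Step 3
Reactants: 5 (5R)-7,7-dimethoxy-5-(prop-1-en-2-yl)hept-1-yne
Product: 6 (3R)-3-(prop-1-en-2-yl)hept-6-ynal
Conditions: oxalic acid (aq.), THF, rt
Reagents that add atoms: water, O
Why: Acid-catalysed acetal hydrolysis frees the aldehyde; the stereocentre is β to the carbonyl and cannot epimerise.

Step 4
Reactants: 6 (3R)-3-(prop-1-en-2-yl)hept-6-ynal
Product: 7 (5R)-2-methyl-5-(prop-1-en-2-yl)non-1-en-8-yn-3-ol (C3 epimers)
Conditions: CH2=C(CH3)MgBr (1.3 equiv), THF, −78 °C; then H2O
Reagents that add atoms: isopropenylmagnesium bromide, CC(=C)[Mg]Br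
Why: Grignard 1,2-addition to the aldehyde at −78 °C outpaces deprotonation of the alkyne, and the new carbinol centre (C3) forms as an epimer mixture that does not matter because this carbon becomes sp2 in step 7.

Step 5
Reactants: 7 (5R)-2-methyl-5-(prop-1-en-2-yl)non-1-en-8-yn-3-ol (C3 epimers)
Product: 9 (2E,6R)-3,9-dimethyl-6-(prop-1-en-2-yl)deca-2,9-diene-1,8-diol (C8 epimers), via alkenylalane 8 (not isolated)
Conditions: AlMe3 (3.5 equiv), Cp2ZrCl2 (0.25 equiv), CH2Cl2, 0 °C → rt; then (CH2O)n, THF, 0 °C → rt; then H2O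
Reagents that add atoms: trimethylaluminium, C[Al](C)C; formaldehyde (as paraformaldehyde), C=O
Why: Negishi zirconium-catalysed carboalumination adds CH3 and Al syn across the terminal alkyne with CH3 on the internal carbon, and the alkenyl–Al bond then adds to formaldehyde with retention, so C11=C12 should form as the 11E isomer only, the free hydroxyl being carried as its aluminium alkoxide and the 1,1-disubstituted alkenes staying inert.

Step 6
Reactants: 9 (2E,6R)-3,9-dimethyl-6-(prop-1-en-2-yl)deca-2,9-diene-1,8-diol (C8 epimers)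
Product: 10 (5R,8E)-10-{[tert-butyl(dimethyl)silyl]oxy}-2,8-dimethyl-5-(prop-1-en-2-yl)deca-1,8-dien-3-ol (C3 epimers)
Conditions: TBSCl (1.05 equiv), imidazole, CH2Cl2, −20 → 0 °C
Reagents that add atoms: tert-butyldimethylsilyl chloride, CC(C)(C)[Si](C)(C)Cl
Why: Silylation with the bulky chlorosilane is selective for the primary allylic hydroxyl over the secondary one.

Step 7
Reactants: 10 (5R,8E)-10-{[tert-butyl(dimethyl)silyl]oxy}-2,8-dimethyl-5-(prop-1-en-2-yl)deca-1,8-dien-3-ol (C3 epimers)
Product: 12 ethyl (4E,7R,10E)-12-{[tert-butyl(dimethyl)silyl]oxy}-4,10-dimethyl-7-(prop-1-en-2-yl)dodeca-4,10-dienoate, via ketene acetal 11 (not isolated)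
Conditions: CH3C(OEt)3 (6 equiv), EtCO2H (cat.), 140 °C, EtOH distilled off
Reagents that add atoms: triethyl orthoacetate, CC(OCC)(OCC)OCC
Why: Johnson–Claisen rearrangement: the mixed ketene acetal rearranges through a chair transition state with the C2 chain equatorial, which forms the C5–C6 bond and the 3E trisubstituted alkene and erases the C3 epimer mixture.

Step 8
Reactants: 12 ethyl (4E,7R,10E)-12-{[tert-butyl(dimethyl)silyl]oxy}-4,10-dimethyl-7-(prop-1-en-2-yl)dodeca-4,10-dienoate
Product: 14 (5S)-5-[(1R,3R,6E)-8-{[tert-butyl(dimethyl)silyl]oxy}-1-hydroxy-6-methyl-3-(prop-1-en-2-yl)oct-6-en-1-yl]-5-methyloxolan-2-one, via epoxy ester 13 (not isolated)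
Conditions: 1,2:4,5-di-O-isopropylidene-β-D-erythro-2,3-hexodiulo-2,6-pyranose (Shi ketone from D-fructose, 0.3 equiv), Oxone (2KHSO5·KHSO4·K2SO4, 1.4 equiv), K2CO3, aq. Na2B4O7 buffer, Bu4NHSO4, MeCN/CH2(OMe)2, 0 °C; extractive work-up; then camphorsulfonic acid (0.1 equiv), wet CH2Cl2, 0 °C → rt
Reagents that add atoms: potassium peroxymonosulfate (from Oxone), [K+].[O-]S(=O)(=O)OO; water, O
Why: Shi epoxidation under catalyst control should deliver oxygen to one face of the electron-rich 3E alkene to give the (3R,4R)-epoxide (C11=C12 is deactivated and shielded by its allylic silyloxy group and the 1,1-disubstituted alkene is the slowest class), and acid then lets the ester carbonyl open the epoxide 5-exo at the tertiary C4 with inversion, which sets C3 (R, retained) and C4 (S).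

Step 9
Reactants: 14 the hydroxy γ-lactone from step 8; 15 2-bromoprop-2-en-1-ol
Product: 17 (6S,7R,9R,12E)-14-{[tert-butyl(dimethyl)silyl]oxy}-1,6,7-trihydroxy-6,12-dimethyl-2-methylidene-9-(prop-1-en-2-yl)tetradec-12-en-3-one, via dilithio reagent 16 (not isolated)
Conditions: 15 (2.6 equiv), t-BuLi (7.8 equiv), Et2O, −78 → 0 °C; then 14, THF, −78 °C; then H2O
Reagents that add atoms: none
Why: Br/Li exchange gives the 2-lithioallyl alkoxide, which should add only once to the lactone carbonyl because the tetrahedral lithium lactolate is stable at −78 °C and collapses on work-up, releasing the C7 α-(hydroxymethyl)vinyl ketone and the free tertiary C4 hydroxyl (nucleophilic acyl substitution of a lactone by an organolithium).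

Step 10
Reactants: 17 the triol enone from step 9
Product: 18 [(6S,7R,9R,12E)-7-acetoxy-14-{[tert-butyl(dimethyl)silyl]oxy}-6-hydroxy-6,12-dimethyl-2-methylidene-3-oxo-9-(prop-1-en-2-yl)tetradec-12-en-1-yl] acetate
Conditions: Ac2O (2.5 equiv), pyridine, 4-(dimethylamino)pyridine (cat.), CH2Cl2, 0 °C
Reagents that add atoms: acetic anhydride, CC(=O)OC(C)=O
Why: Acetylation caps the secondary C3 hydroxyl, which installs the acetate of the target and blocks a competing five-ring ether closure, and turns the primary allylic hydroxyl into a leaving group, while the hindered tertiary C4 hydroxyl does not react.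

Step 11
Reactants: 18 the diacetate from step 10
Product: 20 (2S,3R,5R)-2-[4-(acetoxymethyl)-3-oxopent-4-en-1-yl]-5-[(3E)-5-{[tert-butyl(dimethyl)silyl]oxy}-3-methylpent-3-en-1-yl]-2,6,6-trimethyloxan-3-yl acetate, via alkylmercury trifluoroacetate 19 (not isolated)
Conditions: Hg(OCOCF3)2 (1.05 equiv), NaHCO3 (solid), CH2Cl2, −20 °C; then Bu3SnH (1.2 equiv), azobisisobutyronitrile (cat.), PhMe, rt
Reagents that add atoms: none
Why: Intramolecular oxymercuration–demercuration: divalent mercury activates the isopropenyl group, the C4 hydroxyl attacks its tertiary carbon C15 in a 6-exo Markovnikov closure that forms the oxane ring without a new stereocentre, and tin hydride replaces mercury by hydrogen in a radical chain, the enone being too electron-poor to be mercurated and the mercurinium ion at C11=C12 reverting for lack of an internal nucleophile.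

Step 12
Reactants: 20 the oxane diacetate from step 11
Product: 21 (2S,3R,5R)-5-[(3E)-5-{[tert-butyl(dimethyl)silyl]oxy}-3-methylpent-3-en-1-yl]-2,6,6-trimethyl-2-{3-oxo-4-[(phenylsulfonyl)methyl]pent-4-en-1-yl}oxan-3-yl acetate
Conditions: PhSO2Na (1.2 equiv), DMF, 0 °C → rt
Reagents that add atoms: sodium benzenesulfinate, [Na+].[O-]S(=O)c1ccccc1
Why: SN2′ addition–elimination: the soft sulfinate adds to the enone terminus and acetate leaves from the allylic arm, which gives the same allyl sulfone whichever arm is attacked and leaves the secondary acetate untouched.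

Step 13
Reactants: 21 the allyl sulfone from step 12
Product: 22 (2S,3R,5R)-5-[(3E)-5-bromo-3-methylpent-3-en-1-yl]-2,6,6-trimethyl-2-{3-oxo-4-[(phenylsulfonyl)methyl]pent-4-en-1-yl}oxan-3-yl acetate
Conditions: Ph3PBr2 (1.5 equiv), CH2Cl2, 0 °C → rt
Reagents that add atoms: dibromotriphenylphosphorane, BrP(Br)(c1ccccc1)(c1ccccc1)c1ccccc1
Why: Ph3PBr2 activates the silyl ether oxygen as an alkoxyphosphonium salt and bromide displaces Ph3P=O at the primary allylic carbon (direct conversion of a silyl ether into a bromide), under neutral conditions that should keep the 11E alkene, the acetate and the enone.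

Step 14
Reactants: 22 the bromo sulfone from step 13
Product: 23 (1R,3R,4S,11E)-4,15-epoxy-7-oxocembra-8(19),11-dien-3-yl acetate
Conditions: (Bu3Sn)2 (1.2 equiv), hν (350 nm, Pyrex), PhH, 25–40 °C, 22 added by syringe pump to 1 mM
Reagents that add atoms: none
Why: Proposed new method: Bu3Sn• from photolysed (Bu3Sn)2 abstracts bromine from C10, the 11E allyl radical adds through its unhindered primary terminus C10 to the terminal methylene C9 of the C7-keto-activated acceptor in a 14-endo-trig closure, and the tertiary α-keto radical at C8 expels PhSO2• by β-scission so that the former CH2SO2Ph arm becomes the exocyclic C19 methylene; PhSO2• then cleaves (Bu3Sn)2 to regenerate Bu3Sn•, so the chain needs no hydride donor and an uncyclised radical cannot be reduced. The closest known reaction types are the intermolecular radical allylation of halides by 2-acyl allyl sulfones and stannanes (addition–fragmentation) and the 14-endo macrocyclisation of allylic radicals onto enones used for cembranoid rings; their combination as a ring-closing allyl transfer has not been shown. No stereocentre is created, since C8 ends as an sp2 carbon and C9 and C10 are methylenes. The step needs regioselectivity at the ambident radical, secured by attack through C10 and not the tertiary C12 terminus and by the 14- over the 12-membered ring, and retention of the 11E geometry, secured by the slow C11–C12 rotation of the allyl radical at 25–40 °C. Ring closure over intermolecular addition is secured by high dilution and by the fact that the only fast fate of the adduct radical is loss of the sulfonyl radical.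

Step 15
Reactants: 23 the macrocyclic α-methylene ketone from step 14
Product: 24 (1R,3R,4S,7R,11E)-4,15-epoxy-7-hydroxycembra-8(19),11-dien-3-yl acetate (CNP0202897.1)
Conditions: (S)-1-methyl-3,3-diphenyltetrahydro-1H,3H-pyrrolo[1,2-c][1,3,2]oxazaborole ((S)-Me-CBS, 0.5 equiv), catecholborane (1.5 equiv), PhMe, −78 °C; then MeOH, aq. NH4Cl
Reagents that add atoms: none
Why: CBS reduction: the oxazaborolidine should bind the ketone with the branched alkenyl side (C8) as the large group and deliver hydride from catecholborane to one face, setting C7 as R under reagent control, while the low temperature favours 1,2- over 1,4-reduction.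

**Compound list**

1 | (R)-(+)-limonene | CC1=CC[C@@H](CC1)C(C)=C | starting material
2 | (3R)-6-oxo-3-(prop-1-en-2-yl)heptanal | CC(=O)CC[C@@H](C(C)=C)CC=O | intermediate
3 | (5R)-7,7-dimethoxy-5-(prop-1-en-2-yl)heptan-2-one | CC(=O)CC[C@@H](C(C)=C)CC(OC)OC | intermediate
4 | diethyl (5R)-7,7-dimethoxy-5-(prop-1-en-2-yl)hept-1-en-2-yl phosphate | C=C(OP(=O)(OCC)OCC)CC[C@@H](C(C)=C)CC(OC)OC | intermediate
5 | (5R)-7,7-dimethoxy-5-(prop-1-en-2-yl)hept-1-yne | C#CCC[C@@H](C(C)=C)CC(OC)OC | intermediate
6 | (3R)-3-(prop-1-en-2-yl)hept-6-ynal | C#CCC[C@@H](C(C)=C)CC=O | intermediate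
7 | (5R)-2-methyl-5-(prop-1-en-2-yl)non-1-en-8-yn-3-ol, C3 epimers | C#CCC[C@@H](C(C)=C)CC(O)C(C)=C | intermediate
8 | (E)-alkenyl(dimethyl)alane from syn-addition of CH3–Al to the alkyne of 7, carbinol as its dimethylaluminium alkoxide | C[Al](C)/C=C(\C)CC[C@@H](C(C)=C)CC(O[Al](C)C)C(C)=C | intermediate
9 | (2E,6R)-3,9-dimethyl-6-(prop-1-en-2-yl)deca-2,9-diene-1,8-diol, C8 epimers | OC/C=C(\C)CC[C@@H](C(C)=C)CC(O)C(C)=C | intermediate
10 | (5R,8E)-10-{[tert-butyl(dimethyl)silyl]oxy}-2,8-dimethyl-5-(prop-1-en-2-yl)deca-1,8-dien-3-ol, C3 epimers | CC(C)(C)[Si](C)(C)OC/C=C(\C)CC[C@@H](C(C)=C)CC(O)C(C)=C | intermediate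
11 | 1-ethoxyethenyl ether of 10 (mixed ketene acetal) | CC(C)(C)[Si](C)(C)OC/C=C(\C)CC[C@@H](C(C)=C)CC(OC(=C)OCC)C(C)=C | intermediate
12 | ethyl (4E,7R,10E)-12-{[tert-butyl(dimethyl)silyl]oxy}-4,10-dimethyl-7-(prop-1-en-2-yl)dodeca-4,10-dienoate | CC(C)(C)[Si](C)(C)OC/C=C(\C)CC[C@@H](C(C)=C)C/C=C(\C)CCC(=O)OCC | intermediate
13 | ethyl 3-[(2R,3R)-3-[(2R,5E)-7-{[tert-butyl(dimethyl)silyl]oxy}-5-methyl-2-(prop-1-en-2-yl)hept-5-en-1-yl]-2-methyloxiran-2-yl]propanoate | CC(C)(C)[Si](C)(C)OC/C=C(\C)CC[C@@H](C(C)=C)C[C@H]1O[C@]1(C)CCC(=O)OCC | intermediate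
14 | (5S)-5-[(1R,3R,6E)-8-{[tert-butyl(dimethyl)silyl]oxy}-1-hydroxy-6-methyl-3-(prop-1-en-2-yl)oct-6-en-1-yl]-5-methyloxolan-2-one | CC(C)(C)[Si](C)(C)OC/C=C(\C)CC[C@@H](C(C)=C)C[C@@H](O)[C@]1(C)CCC(=O)O1 | intermediate
15 | 2-bromoprop-2-en-1-ol | OCC(Br)=C | starting material
16 | lithium 2-lithioprop-2-en-1-olate | [Li]OCC([Li])=C | intermediate
17 | (6S,7R,9R,12E)-14-{[tert-butyl(dimethyl)silyl]oxy}-1,6,7-trihydroxy-6,12-dimethyl-2-methylidene-9-(prop-1-en-2-yl)tetradec-12-en-3-one | CC(C)(C)[Si](C)(C)OC/C=C(\C)CC[C@@H](C(C)=C)C[C@@H](O)[C@](C)(CCC(=O)C(=C)CO)O | intermediate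
18 | [(6S,7R,9R,12E)-7-acetoxy-14-{[tert-butyl(dimethyl)silyl]oxy}-6-hydroxy-6,12-dimethyl-2-methylidene-3-oxo-9-(prop-1-en-2-yl)tetradec-12-en-1-yl] acetate | CC(C)(C)[Si](C)(C)OC/C=C(\C)CC[C@@H](C(C)=C)C[C@@H](OC(C)=O)[C@](C)(CCC(=O)C(=C)COC(C)=O)O | intermediate
19 | 20 with one C15 methyl replaced by CH2HgOCOCF3, C15 epimers | CC(C)(C)[Si](C)(C)OC/C=C(\C)CC[C@@H]1C[C@@H](OC(C)=O)[C@](C)(CCC(=O)C(=C)COC(C)=O)OC1(C)C[Hg]OC(=O)C(F)(F)F | intermediate
20 | (2S,3R,5R)-2-[4-(acetoxymethyl)-3-oxopent-4-en-1-yl]-5-[(3E)-5-{[tert-butyl(dimethyl)silyl]oxy}-3-methylpent-3-en-1-yl]-2,6,6-trimethyloxan-3-yl acetate | CC(C)(C)[Si](C)(C)OC/C=C(\C)CC[C@@H]1C[C@@H](OC(C)=O)[C@](C)(CCC(=O)C(=C)COC(C)=O)OC1(C)C | intermediate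
21 | (2S,3R,5R)-5-[(3E)-5-{[tert-butyl(dimethyl)silyl]oxy}-3-methylpent-3-en-1-yl]-2,6,6-trimethyl-2-{3-oxo-4-[(phenylsulfonyl)methyl]pent-4-en-1-yl}oxan-3-yl acetate | CC(C)(C)[Si](C)(C)OC/C=C(\C)CC[C@@H]1C[C@@H](OC(C)=O)[C@](C)(CCC(=O)C(=C)CS(=O)(=O)c2ccccc2)OC1(C)C | intermediate
22 | (2S,3R,5R)-5-[(3E)-5-bromo-3-methylpent-3-en-1-yl]-2,6,6-trimethyl-2-{3-oxo-4-[(phenylsulfonyl)methyl]pent-4-en-1-yl}oxan-3-yl acetate | BrC/C=C(\C)CC[C@@H]1C[C@@H](OC(C)=O)[C@](C)(CCC(=O)C(=C)CS(=O)(=O)c2ccccc2)OC1(C)C | intermediate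
23 | (1R,3R,4S,11E)-4,15-epoxy-7-oxocembra-8(19),11-dien-3-yl acetate | C=C1CC/C=C(\C)CC[C@@H]2C[C@@H](OC(C)=O)[C@](C)(CCC1=O)OC2(C)C | intermediate
24 | (1R,3R,4S,7R,11E)-4,15-epoxy-7-hydroxycembra-8(19),11-dien-3-yl acetate (CNP0202897.1) | C=C1CC/C=C(\C)CC[C@@H]2C[C@@H](OC(C)=O)[C@](C)(CC[C@H]1O)OC2(C)C | target

**Step count and risks**

Total step count: 15. Longest linear sequence: 15 steps, from (R)-(+)-limonene 1.

Steps most likely to fail:

1. Step 14 (proposed new method). The ring closure may be too slow against radical–radical coupling and intermolecular addition to the acceptor or to the product enone, and the allyl radical may lose its 11E geometry or react through C12. The fallback uses known chemistry and sets out from 22. NaN(SiMe3)2 (1.05 equiv) in THF at −78 → 0 °C and 1 mM deprotonates the CH2SO2Ph group, and the α-sulfonyl carbanion alkylates the C10 allylic bromide within the molecule (the classical sulfone-carbanion macrocyclisation), giving (1R,3R,4S,11E)-4,15-epoxy-7-oxo-9-(phenylsulfonyl)cembra-8(19),11-dien-3-yl acetate F1. Bu3SnH with azobisisobutyronitrile in PhH at 80 °C then converts the allylic sulfone into the transposed allylstannane (the stannyl radical adds to C19 and PhSO2• leaves from C9), giving (1R,3R,4S,11E)-4,15-epoxy-7-oxo-19-(tributylstannyl)cembra-8,11-dien-3-yl acetate F2. Protodestannylation with HCl in wet CH2Cl2 protonates C9 and moves the double bond back to C8=C19, so the fallback comes back to the route at 23.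

2. Step 8. Over-epoxidation at C11=C12 or at the isopropenyl group, or insufficient facial control by the catalyst, would erode the C3/C4 stereochemistry. The fallback sets out from 10 and uses hydroxyl-directed chemistry. Sharpless epoxidation in its kinetic-resolution mode (Ti(OiPr)4, D-(−)-diisopropyl tartrate, t-BuOOH, 4 Å sieves, CH2Cl2, −20 °C) should convert only the (3R)-epimer into the erythro epoxy alcohol (1R,3R,6E)-8-{[tert-butyl(dimethyl)silyl]oxy}-6-methyl-1-[(2S)-2-methyloxiran-2-yl]-3-(prop-1-en-2-yl)oct-6-en-1-ol F3. The unreacted (3S)-epimer of 10 is recycled by oxidation and reduction. Dimethyl sodiomalonate (NaOMe, MeOH, reflux) opens the epoxide at its CH2 terminus and the tertiary alkoxide lactonises to methyl (5S)-5-[(1R,3R,6E)-8-{[tert-butyl(dimethyl)silyl]oxy}-1-hydroxy-6-methyl-3-(prop-1-en-2-yl)oct-6-en-1-yl]-5-methyl-2-oxooxolane-3-carboxylate F4. Krapcho dealkoxycarbonylation (LiCl, wet DMSO, 140 °C) brings the fallback back to the route at 14.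

3. Step 11. Mercuration of the trisubstituted C11=C12 alkene, slow closure of the hindered ether between two tertiary carbons, or radical side reactions at the enone during demercuration may lower the conversion. The fallback sets out from 18 and replaces metal activation by a halo-etherification through an isolable intermediate. N-Iodosuccinimide in CH2Cl2/MeCN at 0 °C should give (2S,3R,5R)-2-[4-(acetoxymethyl)-3-oxopent-4-en-1-yl]-5-[(3E)-5-{[tert-butyl(dimethyl)silyl]oxy}-3-methylpent-3-en-1-yl]-6-(iodomethyl)-2,6-dimethyloxan-3-yl acetate F5. Radical deiodination (Bu3SnH, Et3B, air, PhMe, 0 °C) then comes back to the route at 20.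

**Further compounds**

F1 | step 14 | (1R,3R,4S,11E)-4,15-epoxy-7-oxo-9-(phenylsulfonyl)cembra-8(19),11-dien-3-yl acetate, C9 epimers | C=C1C(S(=O)(=O)c3ccccc3)C/C=C(\C)CC[C@@H]2C[C@@H](OC(C)=O)[C@](C)(CCC1=O)OC2(C)C
F2 | step 14 | (1R,3R,4S,11E)-4,15-epoxy-7-oxo-19-(tributylstannyl)cembra-8,11-dien-3-yl acetate | CCCC[Sn](CCCC)(CCCC)CC1=CC/C=C(\C)CC[C@@H]2C[C@@H](OC(C)=O)[C@](C)(CCC1=O)OC2(C)C
F3 | step 8 | (1R,3R,6E)-8-{[tert-butyl(dimethyl)silyl]oxy}-6-methyl-1-[(2S)-2-methyloxiran-2-yl]-3-(prop-1-en-2-yl)oct-6-en-1-ol | CC(C)(C)[Si](C)(C)OC/C=C(\C)CC[C@@H](C(C)=C)C[C@@H](O)[C@]1(C)CO1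
F4 | step 8 | methyl (5S)-5-[(1R,3R,6E)-8-{[tert-butyl(dimethyl)silyl]oxy}-1-hydroxy-6-methyl-3-(prop-1-en-2-yl)oct-6-en-1-yl]-5-methyl-2-oxooxolane-3-carboxylate, C3 epimers | CC(C)(C)[Si](C)(C)OC/C=C(\C)CC[C@@H](C(C)=C)C[C@@H](O)[C@]1(C)CC(C(=O)OC)C(=O)O1
F5 | step 11 | (2S,3R,5R)-2-[4-(acetoxymethyl)-3-oxopent-4-en-1-yl]-5-[(3E)-5-{[tert-butyl(dimethyl)silyl]oxy}-3-methylpent-3-en-1-yl]-6-(iodomethyl)-2,6-dimethyloxan-3-yl acetate, C6 epimers | CC(C)(C)[Si](C)(C)OC/C=C(\C)CC[C@@H]1C[C@@H](OC(C)=O)[C@](C)(CCC(=O)C(=C)COC(C)=O)OC1(C)CI
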